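## Analysis of the target

Target 15 is (3R,5S)-1-(4-hydroxy-3-methoxyphenyl)dodecane-3,5-diyl diacetate. It is an open C12 chain whose only ring is the guaiacyl arene on C1, and C6–C12 form an unbranched heptyl tail. The two stereocentres, C3 (R) and C5 (S), both carry acetoxy groups, are separated by the C4 methylene and stand in a 1,3-syn relationship. The sensitive functions are the two secondary acetates (cleaved by base and nucleophiles) and the free, electron-rich phenol. The phenol must be masked through every organometallic and oxidative step and must end free while the two alkanols end acetylated, so the three hydroxyls have to be told apart. The difficulty is that the chain offers no handle besides the oxygens: each carbinol carbon is flanked by two methylenes of similar size (C2/C4 at C3, C4/C6 at C5), so substrate-based facial control is weak and both absolute and relative configuration must come from reagents. The plan rests on the C3–C4–C5 triad, two C–O carbons on either side of one CH2. With boron in place of each oxygen this is a 1,3-bis(boronic ester), the one-carbon homologue, at the primary boron, of the 1,2-bis(boronic ester) made by adding a B–B bond across C4=C5 of a nine-carbon terminal alkene.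

## Retrosynthetic reasoning

**15 to 14 (phenolic O–Si).** The last operation only unmasks the phenol. A bulky silyl ether is chosen because it resists alkyllithium bases and leaves with buffered fluoride, conditions under which the two acetates stay in place. The forward step has to cleave Ar–O–Si without ester cleavage.

**14 to 13 (two acetate C–O bonds).** The C3 and C5 hydroxyls are acetylated while the phenol is still silylated. This ordering is what distinguishes the alkanols from the phenol, so no selective acylation is needed.

**13 to 12 (C3–O and C5–O).** Both carbinol oxygens are traced back to C–B bonds. Oxidation of a boronic ester proceeds with retention, so the configuration of 12 is that of 13, and both oxygens are introduced in one operation.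

**12 to 6 and 9 (C3–C4).** This is the strategic cut. It divides the chain into C1–C3, which is exactly the aryl-propyl unit of 1, and C4–C12, which is exactly the carbon skeleton of 7. C4 is the primary, unhindered boron-bearing carbon of 9, the one position a bulky carbenoid will attack. C3 becomes the carbenoid carbon: carbamate 6 is deprotonated enantioselectively to organolithium 10, which adds to the primary boron of 9 to give ate complex 11. A 1,2-shift of C4 from boron to C3 then forms the bond and places boron on C3. The mirror-image cut at C4–C5 would need a four-carbon aryl alkene not available from 1 without homologation. The forward step must deliver enantioselective lithiation, attack at the primary boron only, and a stereospecific shift.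

**9 to 7 and 8 (C4–B and C5–B).** Both C–B bonds come from addition of the B–B bond of 8 across the alkene of 7. A chiral catalyst fixes C5, independently of everything that follows.

**6 to 4 and 5 (carbamate C–O).** Acylation of primary alcohol 4 with carbamoyl chloride 5 installs the group that directs lithiation and later serves as the leaving group.

**4 to 2 (via 3) and 2 to 1.** The primary hydroxyl comes from anti-Markovnikov hydration of the allyl group of 2 through borane 3. Compound 2 is the silyl ether of 1, so all of C1–C3 and the arene come from one cheap phenol.

## Alternatives that were turned down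

**Alternative 1:** Here the C5–O bond would be formed in the key step.
- Disconnection: diol A2, (3R,5E)-1-[4-(benzyloxy)-3-methoxyphenyl]dodec-5-ene-3,7-diol, already holds the C3 carbinol and an allylic hydroxyl at C7 of either configuration.
- Forward key step: with a perrhenate catalyst (heptavalent rhenium) the C7 perrhenate ester would undergo a [3,3] shift that places oxygen on C5 and moves the alkene to C6=C7. The 1,3-diol so revealed would be drained from the equilibrium by acetal exchange with an aromatic aldehyde acetal, giving the all-equatorial 2-phenyl-1,3-dioxane A1.
- For it: the syn relationship is enforced thermodynamically by the chair acetal, C5 needs no chiral reagent, the C7 configuration is irrelevant, the catalyst is cheap and nothing is cryogenic. On relative configuration it is at least as secure as the chosen plan, which depends on two separate reagent-controlled events.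
- Against it for 15: A2 must first be built with C3 enantioenriched, by an asymmetric carbonyl addition plus a chain-joining step. The transposition passes through allyl-cation character in the presence of an electron-rich arene, so elimination and loss of alkene geometry are possible. A1 still carries an alkene, an acetal and a benzyl ether; removing them by hydrogenation exposes phenol and diol together, so the phenol/alkanol distinction must be rebuilt by peracetylation and selective aryl ester cleavage.
- Comparison: an estimated nine to ten steps against eight. The chosen route sets C3 and C5 independently, so either C3 epimer is available by choice of diamine antipode, and it needs no redox correction after the key step.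

**Alternative 2:** The syn-1,3-diol would be taken whole from a ring.
- Disconnection: meso cis-3,5-bis(tert-butyldimethylsilyloxy)cyclohexanone A4, whose two α-methylenes are enantiotopic.
- Forward key step: a chiral lithium amide removes a proton from one α-methylene and a silyl chloride traps the enolate as the enantioenriched silyl enol ether A3. Oxidative cleavage of its C=C bond would then open the ring to a six-carbon chain with an aldehyde at one end and a carboxyl at the other, corresponding to C2–C7 of 15.
- For it: the syn relationship is built into the meso precursor and cannot erode, and one enantiotopic-group-selective step fixes both absolute configurations. On this point it is stronger than the chosen route, which needs two asymmetric steps.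
- Against it: the key step forms no skeletal bond and only six of the twelve chain carbons come from the ring. The base is stoichiometric and its enantiomeric ratio is inherited by both centres. The ring-opened fragment carries an α-silyloxy aldehyde prone to epimerisation and elimination. Both termini then need separate extension (aryl-methylene on one side, pentyl on the other) through olefinations, reductions and hydrogenation, followed by exchange of silyl ethers for acetates.
- Comparison: well over a dozen linear steps. The chosen plan is convergent, forms C3–C4 and the C3 stereocentre in the same operation, and carries both oxygens as boron until a single oxidation.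

**Alternative 3:** The aryl–C1 bond would be cut.
- Disconnection: cyclopropanol A6, 1-[(S)-2-(tert-butyldimethylsilyloxy)nonyl]cyclopropan-1-ol, made by titanium-mediated cyclopropanation of a β-silyloxy ester, and aryl bromide A7, 1-(benzyloxy)-4-bromo-2-methoxybenzene.
- Forward key step: zerovalent palladium inserts into the C–Br bond of A7, the cyclopropanol binds as its alkoxide and opens by β-carbon elimination to a palladium homoenolate, and reductive elimination gives the β-aryl ketone A5, the O-benzyl O-silyl derivative of (S)-[8]-gingerol.
- For it: the route is convergent and catalytic, the arene enters late, and C5 would come from a very reliable asymmetric reduction of a β-keto ester. As a way to make the aryl–C1 bond it is more direct than carrying an allyl arene through hydroboration.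
- Against it: the key step creates no stereocentre. C3 arrives as a ketone and must be reduced 1,3-syn, which needs the free C5 hydroxyl (desilylation, then chelate-controlled hydride delivery) and leaves the diastereomer ratio to substrate control. The palladium homoenolate can undergo β-hydride elimination to the enone, and the electron-rich bromide A7 should add slowly to palladium.
- Comparison: keto ester preparation, reduction, silylation, cyclopropanation, coupling, desilylation, ketone reduction, acetylation and debenzylation come to about nine steps, no shorter than the chosen route. In the chosen route C3 is fixed by the reagent in the very step that forms C3–C4.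

Key step: step 5

Assumption: the ligand antipode in step 4 is specified by its outcome, (R)-9. This is assumed to be the (R,R)-antipode of the TADDOL-derived phenylphosphonite; if the sense of induction is the reverse, the (S,S)-ligand is used and nothing else changes.

Remark on descriptors: the nonane stereocentre is labelled R in 9 and 11 and S (as C5) in 12–15 although its geometry never changes. Only the CIP ranking of its neighbours changes when C4 acquires the C3 substituent.

## Route

Step 1
Reactants: 1 eugenol (4-allyl-2-methoxyphenol)
Product: 2 (4-allyl-2-methoxyphenoxy)triisopropylsilane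
Conditions: TIPSCl, imidazole, DMF, 0 °C to rt
Reagents that add atoms: triisopropylsilyl chloride, CC(C)[Si](Cl)(C(C)C)C(C)C
Why: Imidazole-mediated silylation of a phenol. The triisopropylsilyl ether is chosen because it withstands alkyllithium bases and brief aqueous base yet leaves with fluoride.

Step 2
Reactants: 2 (4-allyl-2-methoxyphenoxy)triisopropylsilane
Product: 4 3-[3-methoxy-4-(triisopropylsilyloxy)phenyl]propan-1-ol, via B-alkyl-9-borabicyclo[3.3.1]nonane 3 (not isolated)
Conditions: 9-BBN, THF, 0 °C to rt; then NaOH, H2O2, 0 °C to rt
Reagents that add atoms: 9-borabicyclo[3.3.1]nonane, B1C2CCCC1CCC2 (its atoms are carried in 3 only); hydrogen peroxide, OO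
Why: Anti-Markovnikov hydroboration–oxidation. The bulky dialkylborane places boron on the terminal carbon of the allyl group, and cold, brief alkaline peroxide should spare the hindered aryl silyl ether.

Step 3
Reactants: 4 3-[3-methoxy-4-(triisopropylsilyloxy)phenyl]propan-1-ol; 5 N,N-diisopropylcarbamoyl chloride
Product: 6 3-[3-methoxy-4-(triisopropylsilyloxy)phenyl]propyl N,N-diisopropylcarbamate
Conditions: Et3N, CH2Cl2, reflux
Reagents that add atoms: none
Why: O-Acylation of a primary alcohol with a carbamoyl chloride. The hindered carbamate cannot be attacked at its carbonyl by s-BuLi and will serve in step 5 as directing group for α-lithiation and as leaving group.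

Step 4
Reactants: 7 1-nonene; 8 bis(pinacolato)diboron
Product: 9 (R)-2,2'-(nonane-1,2-diyl)bis(4,4,5,5-tetramethyl-1,3,2-dioxaborolane) [(R)-1,2-bis(pinacolboryl)nonane]
Conditions: Pt(dba)3 (cat.), TADDOL-derived phenylphosphonite with 3,5-diisopropylphenyl groups (cat., antipode giving (R)-9), THF, 80 °C pre-complexation, then 60 °C
Reagents that add atoms: none
Why: Enantioselective platinum-catalysed alkene diboration. The B–B bond adds oxidatively to zerovalent platinum, the alkene inserts into Pt–B inside the chiral phosphonite pocket (enantio-determining), and C–B reductive elimination delivers both borons to one face of C4=C5, which sets the future C5 stereocentre.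

Step 5
Reactants: 6 3-[3-methoxy-4-(triisopropylsilyloxy)phenyl]propyl N,N-diisopropylcarbamate; 9 (R)-1,2-bis(pinacolboryl)nonane
Product: 12 (3R,5S)-1-[3-methoxy-4-(triisopropylsilyloxy)phenyl]-3,5-bis(4,4,5,5-tetramethyl-1,3,2-dioxaborolan-2-yl)dodecane, via lithiated carbamate 10 (not isolated), via lithium boronate complex 11 (not isolated)
Conditions: s-BuLi, (−)-sparteine, Et2O, −78 °C; then 9, Et2O, −78 °C; then warm to reflux
Reagents that add atoms: sec-butyllithium, CCC(C)[Li] (its lithium is carried in 10 and 11 only)
Why: s-BuLi bound to (−)-sparteine removes the pro-S hydrogen on the carbamate-bearing carbon of 6, directed by the carbamate carbonyl, and gives the configurationally stable (S)-organolithium 10. The carbon of 10 adds to the primary boron of 9 with retention to give ate complex 11; on warming, C4 shifts from boron to C3 anti-periplanar to the carbamate C–O bond, which leaves with inversion, and this 1,2-metallate rearrangement forms the C3–C4 bond. The closest known reaction type is the lithiation–borylation homologation of the primary boron of enantioenriched 1,2-bis(boronic esters) with sparteine-ligated lithiated alkyl carbamates, for which 3-arylpropyl carbamates are standard lithiation substrates. No ring is closed. The new stereocentre C3 is controlled by the reagent alone, through retention at boron capture followed by inversion in the shift, which with (−)-sparteine places boron as required for 3R; C5 is not involved and keeps the geometry set in step 4. The step needs site selectivity between the two borons, which sterics should secure: the secondary boron next to the heptyl chain does not accept the bulky diamine-bound carbenoid at −78 °C, and 10 is kept to a small excess (s-BuLi slightly short of 6) so that the secondary C–B bonds of 11 and 12 are not homologated. It also needs α-lithiation to outrun ortho-metalation of the arene, which the carbonyl-directed deprotonation and the hindered silyl ether should ensure.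

Step 6
Reactants: 12 (3R,5S)-1-[3-methoxy-4-(triisopropylsilyloxy)phenyl]-3,5-bis(pinacolboryl)dodecane
Product: 13 (3R,5S)-1-[3-methoxy-4-(triisopropylsilyloxy)phenyl]dodecane-3,5-diol
Conditions: H2O2, NaOH, THF, 0 °C to rt
Reagents that add atoms: hydrogen peroxide, OO
Why: Oxidation of alkylboronic esters with alkaline hydrogen peroxide. Hydroperoxide adds to boron and the alkyl group migrates from boron to oxygen with retention, so both carbinol configurations follow from 12; low temperature and short exposure are chosen to keep the aryl silyl ether.

Step 7
Reactants: 13 (3R,5S)-1-[3-methoxy-4-(triisopropylsilyloxy)phenyl]dodecane-3,5-diol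
Product: 14 (3R,5S)-1-[3-methoxy-4-(triisopropylsilyloxy)phenyl]dodecane-3,5-diyl diacetate
Conditions: Ac2O, pyridine, DMAP (cat.), CH2Cl2, rt
Reagents that add atoms: acetic anhydride, CC(=O)OC(C)=O
Why: DMAP-catalysed acylation of secondary alcohols. The phenol is still silylated, so only the C3 and C5 hydroxyls are acetylated and no stereocentre is touched.

Step 8
Reactants: 14 (3R,5S)-1-[3-methoxy-4-(triisopropylsilyloxy)phenyl]dodecane-3,5-diyl diacetate
Product: 15 (3R,5S)-1-(4-hydroxy-3-methoxyphenyl)dodecane-3,5-diyl diacetate
Conditions: Bu4NF, AcOH, THF, 0 °C
Reagents that add atoms: none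
Why: Fluoride-induced cleavage of an aryl silyl ether. Acetic acid buffers the phenoxide so that the acetates should be neither cleaved nor transferred to the phenol.

## Compound list

1 | eugenol (4-allyl-2-methoxyphenol) | C=CCc1ccc(O)c(OC)c1 | starting material
2 | (4-allyl-2-methoxyphenoxy)triisopropylsilane | C=CCc1ccc(O[Si](C(C)C)(C(C)C)C(C)C)c(OC)c1 | intermediate
3 | 9-{3-[3-methoxy-4-(triisopropylsilyloxy)phenyl]propyl}-9-borabicyclo[3.3.1]nonane (not isolated) | COc1cc(CCCB2C3CCCC2CCC3)ccc1O[Si](C(C)C)(C(C)C)C(C)C | intermediate
4 | 3-[3-methoxy-4-(triisopropylsilyloxy)phenyl]propan-1-ol | COc1cc(CCCO)ccc1O[Si](C(C)C)(C(C)C)C(C)C | intermediate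
5 | N,N-diisopropylcarbamoyl chloride | CC(C)N(C(C)C)C(Cl)=O | starting material
6 | 3-[3-methoxy-4-(triisopropylsilyloxy)phenyl]propyl N,N-diisopropylcarbamate | COc1cc(CCCOC(=O)N(C(C)C)C(C)C)ccc1O[Si](C(C)C)(C(C)C)C(C)C | intermediate
7 | 1-nonene | CCCCCCCC=C | starting material
8 | bis(pinacolato)diboron | CC1(C)OB(OC1(C)C)B1OC(C)(C)C(C)(C)O1 | starting material
9 | (R)-2,2'-(nonane-1,2-diyl)bis(4,4,5,5-tetramethyl-1,3,2-dioxaborolane) | CCCCCCC[C@@H](CB1OC(C)(C)C(C)(C)O1)B1OC(C)(C)C(C)(C)O1 | intermediate
10 | (S)-1-lithio-3-[3-methoxy-4-(triisopropylsilyloxy)phenyl]propyl N,N-diisopropylcarbamate (not isolated; present as its (−)-sparteine complex, diamine omitted from the SMILES) | CC(C)N(C(C)C)C(=O)O[C@H](CCc1ccc(O[Si](C(C)C)(C(C)C)C(C)C)c(OC)c1)[Li] | intermediate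
11 | lithium boronate complex from C-attack of 10 on the primary boron of 9 (not isolated; S at the carbamate-bearing carbon, nonane stereocentre as in 9) | [Li+].CCCCCCC[C@@H](C[B-]1(OC(C)(C)C(C)(C)O1)[C@@H](CCc1ccc(O[Si](C(C)C)(C(C)C)C(C)C)c(OC)c1)OC(=O)N(C(C)C)C(C)C)B1OC(C)(C)C(C)(C)O1 | intermediate
12 | (3R,5S)-1-[3-methoxy-4-(triisopropylsilyloxy)phenyl]-3,5-bis(4,4,5,5-tetramethyl-1,3,2-dioxaborolan-2-yl)dodecane | CCCCCCC[C@@H](C[C@@H](CCc1ccc(O[Si](C(C)C)(C(C)C)C(C)C)c(OC)c1)B1OC(C)(C)C(C)(C)O1)B1OC(C)(C)C(C)(C)O1 | intermediate
13 | (3R,5S)-1-[3-methoxy-4-(triisopropylsilyloxy)phenyl]dodecane-3,5-diol | CCCCCCC[C@@H](C[C@@H](CCc1ccc(O[Si](C(C)C)(C(C)C)C(C)C)c(OC)c1)O)O | intermediate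
14 | (3R,5S)-1-[3-methoxy-4-(triisopropylsilyloxy)phenyl]dodecane-3,5-diyl diacetate | CCCCCCC[C@@H](C[C@@H](CCc1ccc(O[Si](C(C)C)(C(C)C)C(C)C)c(OC)c1)OC(C)=O)OC(C)=O | intermediate
15 | (3R,5S)-1-(4-hydroxy-3-methoxyphenyl)dodecane-3,5-diyl diacetate | CCCCCCC[C@@H](C[C@@H](CCc1ccc(O)c(OC)c1)OC(C)=O)OC(C)=O | target

## Step count and least certain steps

Total: 8 steps. Longest linear sequence: 7 steps (steps 1, 2, 3, 5, 6, 7, 8 from eugenol); step 4 is a one-step branch.

**Step 5 (key step).**
- What may go wrong: sluggish or reversible capture of the diamine-bound carbenoid by the primary boron, so that the organolithium decomposes on warming before the shift. Incomplete discrimination between primary and secondary boron would lead to over-homologation if the carbenoid is in excess. Imperfect enantioselection in the deprotonation would appear as the anti diastereomer.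
- Fallback (sets out from 9 and 4, returns at 13): the C3–C4 bond is kept but made by epoxide opening with an acyl anion equivalent, and C3 is set afterwards by 1,3-induction.
  - From 9, H2O2/NaOH should give (S)-nonane-1,2-diol F1. Selective primary sulfonylation (TsCl, Et3N, catalytic Bu2SnO) gives (S)-2-hydroxynonyl 4-methylbenzenesulfonate F2, and K2CO3 in MeOH closes (S)-2-heptyloxirane F3.
  - From 4, Dess–Martin oxidation gives 3-[3-methoxy-4-(triisopropylsilyloxy)phenyl]propanal F4, and propane-1,3-dithiol with BF3·OEt2 gives 2-{2-[3-methoxy-4-(triisopropylsilyloxy)phenyl]ethyl}-1,3-dithiane F5.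
  - Lithiation of F5 (t-BuLi, THF/HMPA, −78 °C) and addition to the terminal carbon of F3 gives (S)-1-(2-{2-[3-methoxy-4-(triisopropylsilyloxy)phenyl]ethyl}-1,3-dithian-2-yl)nonan-2-ol F6.
  - MeI/CaCO3 in aqueous MeCN unmasks (S)-5-hydroxy-1-[3-methoxy-4-(triisopropylsilyloxy)phenyl]dodecan-3-one F7.
  - Narasaka–Prasad reduction (Et2BOMe, NaBH4, THF/MeOH, −78 °C) delivers hydride through the boron chelate and gives 13.

**Step 4.**
- What may go wrong: erosion of enantioselectivity through unligated platinum or incomplete pre-complexation of the air-sensitive catalyst. Any minor enantiomer of 9 is carried into the anti diastereomer of 12.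
- Fallback (sets out from 7, returns at 9): the two C–B bonds are made one at a time. Cross-metathesis of 7 with vinylboronic acid pinacol ester, using (H2IMes)(PCy3)Cl2Ru=CHPh (second-generation Grubbs catalyst) in CH2Cl2 at 40 °C, should give (E)-4,4,5,5-tetramethyl-2-(non-1-en-1-yl)-1,3,2-dioxaborolane F8. Enantioselective copper-catalysed protoboration (CuCl, NaOt-Bu, a chiral N-heterocyclic carbene ligand of the antipode giving (R)-9, 8, MeOH, THF) adds boron to the heptyl-bearing carbon and hydrogen to the boron-bearing carbon, giving 9.

**Step 6.**
- What may go wrong: loss of the aryl silyl ether through attack of hydroxide or hydroperoxide at silicon, and incomplete oxidation of the two hindered secondary C–B bonds, which tempts longer or warmer exposure.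
- Fallback (sets out from 12, returns at 15): the phenol is distinguished by ester reactivity, not by the silyl ether. Oxidation with excess H2O2/NaOH at rt, followed by Bu4NF if any silyl ether remains, gives (3R,5S)-1-(4-hydroxy-3-methoxyphenyl)dodecane-3,5-diol F9. Ac2O/pyridine/DMAP gives (3R,5S)-1-(4-acetoxy-3-methoxyphenyl)dodecane-3,5-diyl diacetate F10. Pyrrolidine in CH2Cl2 at 0 °C removes only the aryl acetate, since a phenyl ester is a far better acyl donor than an alkyl ester, and gives 15.

## Further compounds

F1 | step 5 | (S)-nonane-1,2-diol | CCCCCCC[C@@H](CO)O
F2 | step 5 | (S)-2-hydroxynonyl 4-methylbenzenesulfonate | CCCCCCC[C@@H](COS(=O)(=O)c1ccc(C)cc1)O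
F3 | step 5 | (S)-2-heptyloxirane | CCCCCCC[C@H]1CO1
F4 | step 5 | 3-[3-methoxy-4-(triisopropylsilyloxy)phenyl]propanal | COc1cc(CCC=O)ccc1O[Si](C(C)C)(C(C)C)C(C)C
F5 | step 5 | 2-{2-[3-methoxy-4-(triisopropylsilyloxy)phenyl]ethyl}-1,3-dithiane | COc1cc(CCC2SCCCS2)ccc1O[Si](C(C)C)(C(C)C)C(C)C
F6 | step 5 | (S)-1-(2-{2-[3-methoxy-4-(triisopropylsilyloxy)phenyl]ethyl}-1,3-dithian-2-yl)nonan-2-ol | CCCCCCC[C@H](O)CC1(CCc2ccc(O[Si](C(C)C)(C(C)C)C(C)C)c(OC)c2)SCCCS1
F7 | step 5 | (S)-5-hydroxy-1-[3-methoxy-4-(triisopropylsilyloxy)phenyl]dodecan-3-one | CCCCCCC[C@H](O)CC(=O)CCc1ccc(O[Si](C(C)C)(C(C)C)C(C)C)c(OC)c1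
F8 | step 4 | (E)-4,4,5,5-tetramethyl-2-(non-1-en-1-yl)-1,3,2-dioxaborolane | CCCCCCC/C=C/B1OC(C)(C)C(C)(C)O1
F9 | step 6 | (3R,5S)-1-(4-hydroxy-3-methoxyphenyl)dodecane-3,5-diol | CCCCCCC[C@@H](C[C@@H](CCc1ccc(O)c(OC)c1)O)O
F10 | step 6 | (3R,5S)-1-(4-acetoxy-3-methoxyphenyl)dodecane-3,5-diyl diacetate | CCCCCCC[C@@H](C[C@@H](CCc1ccc(OC(C)=O)c(OC)c1)OC(C)=O)OC(C)=O
A1 | alternative 1 | all-cis 4-{2-[4-(benzyloxy)-3-methoxyphenyl]ethyl}-6-[(E)-hept-1-en-1-yl]-2-phenyl-1,3-dioxane | CCCCC/C=C/[C@H]1C[C@@H](CCc2ccc(OCc3ccccc3)c(OC)c2)O[C@@H](c2ccccc2)O1
A2 | alternative 1 | (3R,5E)-1-[4-(benzyloxy)-3-methoxyphenyl]dodec-5-ene-3,7-diol (either C7 epimer) | CCCCCC(O)/C=C/C[C@H](O)CCc1ccc(OCc2ccccc2)c(OC)c1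
A3 | alternative 2 | enantioenriched cis-3,5-bis(tert-butyldimethylsilyloxy)-1-(trimethylsilyloxy)cyclohexene | C[Si](C)(C)OC1=C[C@@H](O[Si](C)(C)C(C)(C)C)C[C@@H](O[Si](C)(C)C(C)(C)C)C1
A4 | alternative 2 | meso cis-3,5-bis(tert-butyldimethylsilyloxy)cyclohexanone | O=C1C[C@@H](O[Si](C)(C)C(C)(C)C)C[C@@H](O[Si](C)(C)C(C)(C)C)C1
A5 | alternative 3 | (S)-1-[4-(benzyloxy)-3-methoxyphenyl]-5-(tert-butyldimethylsilyloxy)dodecan-3-one | CCCCCCC[C@@H](CC(=O)CCc1ccc(OCc2ccccc2)c(OC)c1)O[Si](C)(C)C(C)(C)C
A6 | alternative 3 | 1-[(S)-2-(tert-butyldimethylsilyloxy)nonyl]cyclopropan-1-ol | CCCCCCC[C@@H](CC1(O)CC1)O[Si](C)(C)C(C)(C)C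
A7 | alternative 3 | 1-(benzyloxy)-4-bromo-2-methoxybenzene | COc1cc(Br)ccc1OCc1ccccc1
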